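**Retrosynthetic overview**

1. Locants follow the carbon chain: C1 lactone C=O, C2 quaternary C–O, C3 CHOH, C4 CH2, C5 quaternary carbon with the lactone oxygen, C6 CH2, C7 CHOH, C8 CH2, C9 and C10 the two ring-fusion CH, C11=C12(CH3), C13 ether CH, C14=C15, C16–C22 heptyl. Rings: cyclopentane C5–C9; cyclohexane C2/C3/C4/C5/C9/C10; delta-lactone bridge C1–O–C5; dihydropyran O/C2/C10/C11/C12/C13.
2. Dihydropyran last: C13–H by Ferrier-type reductive transposition of a dihydropyranone, itself from the C2 hydroxyl and a C11/C13 beta-diketone. The diketone (C11–C12 bond) comes from acylation of the enolate of (E)-dodec-4-en-3-one by a temporary gamma-lactone C11(=O)–O–C5, which also hands the C5 oxygen over to C1 (the delta-lactone of the target).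
3. Cyclohexane: C2–C3 by samarium diiodide pinacol closure of an alpha-keto ester onto an aldehyde arm on C5.
4. Key disconnection C9–C10: ester-tethered intramolecular Michael addition that closes the temporary gamma-lactone. It is possible because the oxygen on C5 is cis-vicinal to the C9–C10 bond on the cyclopentane ring, C7 can be a ketone (C8=C9 enone), and C11 on C10 can be a carboxyl carbon. An O5–C11 ester therefore makes C10 the carbon acid of an oxaloacetate and delivers it to C9 from the oxygen face.
5. Ring order: cyclopentenone (chiral pool; C5 set by 1,2-addition) → gamma-lactone (C9–C10) → cyclohexane (C2–C3) → delta-lactone (lactone exchange) → dihydropyranone → dihydropyran; C7 is corrected last by Mitsunobu inversion.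

Key step: step 5

**Route**

Step 1
Reactants: 1 (R)-4-[(tert-butyldimethylsilyl)oxy]cyclopent-2-en-1-one; 2 (1,3-dioxolan-2-ylmethyl)magnesium bromide
Product: 3 (1R,4R)-4-[(tert-butyldimethylsilyl)oxy]-1-(1,3-dioxolan-2-ylmethyl)cyclopent-2-en-1-ol (OH and OSi cis)
Conditions: 2 (1.5 equiv), CeCl3 (anhydrous), THF, −78 °C; aq. NH4Cl
Reagents that add atoms: none
Why: Organocerium-mediated Grignard 1,2-addition to the enone carbonyl should occur anti to the C4 silyloxy group and so set the future C5 with OH cis to OSi; the minor diastereomer, which would become the enantiomer after step 3, is removed by chromatography.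

Step 2
Reactants: 3 (1R,4R)-4-[(tert-butyldimethylsilyl)oxy]-1-(1,3-dioxolan-2-ylmethyl)cyclopent-2-en-1-ol
Product: 4 (1R,4R)-1-(1,3-dioxolan-2-ylmethyl)cyclopent-2-ene-1,4-diol (cis)
Conditions: Bu4NF, THF, 0 → 23 °C
Reagents that add atoms: none
Why: Fluoride desilylation of a secondary silyl ether; the acetal and the tertiary allylic alcohol are inert.

Step 3
Reactants: 4 (1R,4R)-1-(1,3-dioxolan-2-ylmethyl)cyclopent-2-ene-1,4-diol
Product: 5 (S)-4-(1,3-dioxolan-2-ylmethyl)-4-hydroxycyclopent-2-en-1-one
Conditions: MnO2 (activated), CH2Cl2, 23 °C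
Reagents that add atoms: none
Why: Allylic oxidation with MnO2 should touch only the secondary allylic alcohol (the tertiary one cannot be oxidised), giving the C7-keto enone with C5 as the only stereocentre.

Step 4
Reactants: 6 2,2-dimethyl-1,3-dioxane-4,6-dione; 7 methyl chlorooxoacetate
Product: 8 methyl 2-(2,2-dimethyl-4,6-dioxo-1,3-dioxan-5-ylidene)-2-hydroxyacetate
Conditions: pyridine (2 equiv), CH2Cl2, 0 °C
Reagents that add atoms: none
Why: C-acylation of the cyclic malonate by an acid chloride gives the enolised acyl derivative, a storable precursor of the methoxyoxalyl ketene.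

Step 5
Reactants: 5 (S)-4-(1,3-dioxolan-2-ylmethyl)-4-hydroxycyclopent-2-en-1-one; 8 methyl 2-(2,2-dimethyl-4,6-dioxo-1,3-dioxan-5-ylidene)-2-hydroxyacetate
Product: 10 methyl 2-[6a-(1,3-dioxolan-2-ylmethyl)-2,5-dioxohexahydro-2H-cyclopenta[b]furan-3-yl]-2-oxoacetate (cis-fused; oxoacetyl group on the convex face), via oxaloacetate ester 9 (not isolated)
Conditions: toluene, 90 °C; then 0 °C, Et3N (0.2 equiv)
Reagents that add atoms: none
Why: Heating 8 releases acetone and CO2 and gives the acyl ketene, which is captured by the hindered tertiary alcohol 5 to give beta-keto ester 9; triethylamine then generates the stabilised enolate, whose central carbon C10 adds to C9 of the cyclopentenone (intramolecular Michael addition). The closest known reaction type is the base-mediated cyclisation of acetoacetates and malonates of 4-hydroxycycloalk-2-enones to cis-fused butyrolactones. The gamma-lactone ring closes in the 5-exo-trig mode. C9 is set by the tether: the ester oxygen on C5 can only deliver C10 to its own face, so the lactone is cis-fused. C10 stays epimerisable (beta-dicarbonyl C–H) and should settle with the oxalyl group on the convex face, trans to C8, which is the C9/C10 relationship of the target. The step needs C- over O-alkylation and survival of the beta-acyloxy ketone; both are secured by the soft, strongly acidic beta-dicarbonyl unit, which also buffers the medium against E1cB loss of the carboxylate.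

Step 6
Reactants: 10 methyl 2-[6a-(1,3-dioxolan-2-ylmethyl)-2,5-dioxohexahydro-2H-cyclopenta[b]furan-3-yl]-2-oxoacetate
Product: 11 methyl 2-[2,5-dioxo-6a-(2-oxoethyl)hexahydro-2H-cyclopenta[b]furan-3-yl]-2-oxoacetate
Conditions: 2 M HCl, THF, 23 °C
Reagents that add atoms: water, O
Why: Acid-catalysed acetal hydrolysis unveils the C3 aldehyde; lactone, keto ester and ketone tolerate dilute acid, and an aldol closure from C10 onto C3 would need a trans-fused five-membered ring.

Step 7
Reactants: 11 methyl 2-[2,5-dioxo-6a-(2-oxoethyl)hexahydro-2H-cyclopenta[b]furan-3-yl]-2-oxoacetate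
Product: 12 tricyclic cis-diol: methyl ester with C2(OH)(CO2Me)–C3H(OH) bond closed, C7 ketone, gamma-lactone C11(=O)–O–C5
Conditions: SmI2 (2.5 equiv), MeOH (2 equiv), THF, −78 °C
Reagents that add atoms: none
Why: Samarium diiodide pinacol cyclisation of the easily reduced alpha-keto ester onto the aldehyde should close the cyclohexane through a chair; the axial site at C3 lies under the lactone bridge, so O3 is equatorial, and chelation by trivalent samarium makes the diol cis, which puts the C2 ester equatorial (target C2 and C3), while coupling with the C7 ketone would need a norbornane.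

Step 8
Reactants: 12 tricyclic cis-diol
Product: 13 C2,C3-acetonide C7-dimethyl ketal of 12
Conditions: 2,2-dimethoxypropane/MeOH (4:1), camphorsulfonic acid (cat.), 23 °C
Reagents that add atoms: 2,2-dimethoxypropane, COC(C)(C)OC
Why: Acid-catalysed acetal exchange converts the cis-diol into the acetonide and the C7 ketone into its dimethyl ketal, removing the acidic hydroxyls and the base-labile beta-acyloxy ketone before the enolate step.

Step 9
Reactants: 14 octanal; 15 diethyl (2-oxobutyl)phosphonate
Product: 16 (E)-dodec-4-en-3-one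
Conditions: LiCl, i-Pr2NEt, MeCN, 23 °C
Reagents that add atoms: none
Why: Horner–Wadsworth–Emmons olefination with a stabilised keto phosphonate should give the E-enone that carries C12–C22 and the 12-methyl group.

Step 10
Reactants: 13 acetonide dimethyl ketal; 16 (E)-dodec-4-en-3-one
Product: 18 C11/C13 beta-diketone with delta-lactone C1(=O)–O–C5 (2-oxabicyclo[2.2.2]octanone; acetonide and ketal intact; C12 epimers), via hydroxy diketone ester 17 (not isolated)
Conditions: LiN(i-Pr)2 (2.6 equiv), 16 (2.5 equiv), THF, −78 °C; then 13, −78 → 0 °C; AcOH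
Reagents that add atoms: none
Why: The kinetic (ethyl-side) lithium enolate of 16 should be C-acylated by the strained lactone carbonyl C11 (Claisen-type acylation; C10–H is a bridgehead and cannot enolise), and the released C5 alkoxide then transesterifies onto the cis-1,4 methyl ester at C1, exchanging the gamma- for the delta-lactone without touching a stereocentre.

Step 11
Reactants: 18 beta-diketone delta-lactone
Product: 19 tetracyclic 2,3-dihydro-4H-pyran-4-one (C11 ketone, C12=C13, ring O on C2; C7 ketone; 3-OH free)
Conditions: 2 M HCl, THF, 23 °C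
Reagents that add atoms: water, O
Why: Acid removes the acetonide and the ketal and cyclodehydrates the delta-hydroxy beta-diketone (C2–OH onto C13) to the vinylogous ester; the C3 hydroxyl is anti to C11 across C2–C10 and cannot compete, and the C12 stereocentre disappears.

Step 12
Reactants: 19 tetracyclic dihydropyranone
Product: 20 7,11-diol (7-OH cis to the lactone oxygen; C11 carbinol configuration undefined)
Conditions: NaBH4, CeCl3·7H2O, MeOH, −78 → −20 °C
Reagents that add atoms: none
Why: Luche reduction should reduce the vinylogous-ester carbonyl C11 in the 1,2-sense and the C7 ketone with hydride entering anti to the pseudo-axial C5–O bond, giving mainly the 7-epi alcohol (any trans epimer already has the target configuration and converges after step 13).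

Step 13
Reactants: 20 7,11-diol
Product: 21 7-epi target (dihydropyran complete, C11=C12, C13–H)
Conditions: Et3SiH, BF3·OEt2, CH2Cl2, −78 → −40 °C
Reagents that add atoms: none
Why: Ferrier-type reductive allylic transposition: BF3 ionises the C11 carbinol to the allylic oxocarbenium ion and the silane should deliver hydride to C13 anti to the axial C1 carbonyl on C2, placing the side chain cis to C1 and the double bond at C11=C12.

Step 14
Reactants: 21 7-epi target
Product: 23 target CNP0127096.1, via 4-nitrobenzoate 22 (not isolated)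
Conditions: PPh3, diisopropyl azodicarboxylate, 4-nitrobenzoic acid, THF, 0 → 23 °C; then K2CO3, MeOH, 0 °C
Reagents that add atoms: 4-nitrobenzoic acid, OC(=O)c1ccc(cc1)[N+](=O)[O-]
Why: Mitsunobu inversion (SN2 by the carboxylate) should act only on the unhindered C7 cyclopentanol, the C3 hydroxyl being neopentyl and caged, and mild methanolysis then frees the C7 hydroxyl trans to the lactone oxygen.

**Compound list**

1 | (R)-4-[(tert-butyldimethylsilyl)oxy]cyclopent-2-en-1-one | O=C1C[C@@H](O[Si](C)(C)C(C)(C)C)C=C1 | starting material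
2 | (1,3-dioxolan-2-ylmethyl)magnesium bromide | Br[Mg]CC1OCCO1 | starting material
3 | (1R,4R)-4-[(tert-butyldimethylsilyl)oxy]-1-(1,3-dioxolan-2-ylmethyl)cyclopent-2-en-1-ol | O[C@@]1(CC2OCCO2)C[C@@H](O[Si](C)(C)C(C)(C)C)C=C1 | intermediate
4 | (1R,4R)-1-(1,3-dioxolan-2-ylmethyl)cyclopent-2-ene-1,4-diol | O[C@@]1(CC2OCCO2)C[C@@H](O)C=C1 | intermediate
5 | (S)-4-(1,3-dioxolan-2-ylmethyl)-4-hydroxycyclopent-2-en-1-one | O[C@@]1(CC2OCCO2)CC(=O)C=C1 | intermediate
6 | 2,2-dimethyl-1,3-dioxane-4,6-dione | CC1(C)OC(=O)CC(=O)O1 | starting material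
7 | methyl chlorooxoacetate | COC(=O)C(Cl)=O | starting material
8 | methyl 2-(2,2-dimethyl-4,6-dioxo-1,3-dioxan-5-ylidene)-2-hydroxyacetate | COC(=O)C(O)=C1C(=O)OC(C)(C)OC1=O | intermediate
9 | 4-[(S)-1-(1,3-dioxolan-2-ylmethyl)-4-oxocyclopent-2-en-1-yl] 1-methyl 2-oxobutanedioate | COC(=O)C(=O)CC(=O)O[C@@]1(CC2OCCO2)CC(=O)C=C1 | intermediate
10 | methyl 2-[6a-(1,3-dioxolan-2-ylmethyl)-2,5-dioxohexahydro-2H-cyclopenta[b]furan-3-yl]-2-oxoacetate (cis-fused, oxoacetyl trans to C8) | COC(=O)C(=O)[C@@H]1C(=O)O[C@@]2(CC3OCCO3)CC(=O)C[C@@H]12 | intermediate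
11 | methyl 2-[2,5-dioxo-6a-(2-oxoethyl)hexahydro-2H-cyclopenta[b]furan-3-yl]-2-oxoacetate | COC(=O)C(=O)[C@@H]1C(=O)O[C@@]2(CC=O)CC(=O)C[C@@H]12 | intermediate
12 | tricyclic C2,C3-cis-diol methyl ester (C7 ketone, gamma-lactone C11–O–C5) | COC(=O)[C@@]1(O)[C@H](O)C[C@]23CC(=O)C[C@H]2[C@H]1C(=O)O3 | intermediate
13 | C2,C3-acetonide C7-dimethyl ketal of 12 | COC(=O)[C@@]1(OC(C)(C)O2)[C@H]2C[C@]34CC(OC)(OC)C[C@H]3[C@H]1C(=O)O4 | intermediate
14 | octanal | CCCCCCCC=O | starting material
15 | diethyl (2-oxobutyl)phosphonate | CCC(=O)CP(=O)(OCC)OCC | starting material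
16 | (E)-dodec-4-en-3-one | CCCCCCC/C=C/C(=O)CC | intermediate
17 | ring-opened C5-hydroxy C11/C13 beta-diketone methyl ester (acetonide, ketal; C12 epimers) | COC(=O)[C@@]1(OC(C)(C)O2)[C@H]2C[C@]3(O)CC(OC)(OC)C[C@H]3[C@H]1C(=O)C(C)C(=O)/C=C/CCCCCCC | intermediate
18 | C11/C13 beta-diketone with delta-lactone C1–O–C5 (acetonide, ketal; C12 epimers) | O=C1O[C@@]23CC(OC)(OC)C[C@H]2[C@@H](C(=O)C(C)C(=O)/C=C/CCCCCCC)[C@@]14OC(C)(C)O[C@@H]4C3 | intermediate
19 | tetracyclic dihydropyranone (C11 and C7 ketones, 3-OH) | CCCCCCC/C=C/C1=C(C)C(=O)[C@@H]2[C@@H]3CC(=O)C[C@@]34C[C@@H](O)[C@]2(O1)C(=O)O4 | intermediate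
20 | 7,11-diol (7-OH cis to lactone oxygen; C11 undefined) | CCCCCCC/C=C/C1=C(C)C(O)[C@@H]2[C@@H]3C[C@H](O)C[C@@]34C[C@@H](O)[C@]2(O1)C(=O)O4 | intermediate
21 | 7-epi target | CCCCCCC/C=C/[C@H]1O[C@@]23C(=O)O[C@]4(C[C@@H](O)C[C@H]4[C@H]2C=C1C)C[C@H]3O | intermediate
22 | 7-O-(4-nitrobenzoyl) target | CCCCCCC/C=C/[C@H]1O[C@@]23C(=O)O[C@]4(C[C@H](OC(=O)c5ccc(cc5)[N+](=O)[O-])C[C@H]4[C@H]2C=C1C)C[C@H]3O | intermediate
23 | CNP0127096.1 | CCCCCCC/C=C/[C@H]1O[C@@]23C(=O)O[C@]4(C[C@H](O)C[C@H]4[C@H]2C=C1C)C[C@H]3O | target

**Step count and risks**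

Total step count: 14. Longest linear sequence: 12 steps (steps 1, 2, 3, 5, 6, 7, 8, 10, 11, 12, 13, 14).

Most likely to fail, with fallbacks:

Step 10. The enolate may attack the C1 methyl ester instead of the lactone, or add to a second molecule of enone 16. The tetrahedral adduct may also fail to collapse, so that the C5 alkoxide never forms and the lactone exchange stalls. The fallback replaces the Claisen acylation by an aldol–oxidation sequence and sets out from 13. Reduction of the gamma-lactone with i-Bu2AlH (1.1 equiv, CH2Cl2, −78 °C) should give lactol F1. The lithium enolate of 16 (LiN(i-Pr)2, THF, −78 °C) adds to its open hydroxy-aldehyde form to give beta-hydroxy ketone F2. Dess–Martin periodinane oxidises the secondary C11 carbinol (the tertiary C5 hydroxyl is inert) to the hydroxy diketone 17, here isolated. NaOMe (0.1 equiv, THF/toluene) then closes the delta-lactone, and the route is rejoined at 18.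

Step 13. The delocalised cation may capture hydride at C11 or C15 instead of C13, hydride may enter syn to C1, or the cation may lose a proton to a pyran diene. The fallback uses conjugate reduction and an enol triflate instead of an allylic cation and sets out from 19. Li[(s-Bu)3BH] (3 equiv, THF, −78 °C) should reduce the C7 ketone (again anti to the C5–O bond) and add hydride to C13 of the vinylogous ester, anti to C1. The C11 enolate is trapped at −78 °C with N-phenyl-bis(trifluoromethanesulfonimide) to give enol triflate F3. Pd(OAc)2, PPh3, HCO2H and Bu3N (DMF, 60 °C) then replace the triflate by hydrogen, and the route is rejoined at 21.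

Step 5. Capture of the acyl ketene by the hindered tertiary alcohol may lose out to ketene self-condensation, and the product may shed its carboxylate by E1cB elimination. The fallback forms the C–C bond first and closes the ring by lactonisation; it sets out from 5. Conjugate addition of dimethyl 2-oxobutanedioate (NaOMe 0.2 equiv, MeOH/THF, 0 °C) should give Michael adduct F4. Only the adduct with C10 cis to the C5 hydroxyl can lactonise on the C11 ester, with loss of methanol; the trans adduct is recycled by retro-Michael equilibration. The product is 10.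

Further compounds
F1 | step 10 | C11 lactol of 13 | COC(=O)[C@@]1(OC(C)(C)O2)[C@H]2C[C@]34CC(OC)(OC)C[C@H]3[C@H]1C(O)O4
F2 | step 10 | C11-hydroxy C13-ketone aldol adduct (C5-OH free) | COC(=O)[C@@]1(OC(C)(C)O2)[C@H]2C[C@]3(O)CC(OC)(OC)C[C@H]3[C@H]1C(O)C(C)C(=O)/C=C/CCCCCCC
F3 | step 13 | C11 enol triflate of the 7-epi series | CCCCCCC/C=C/[C@H]1O[C@@]23C(=O)O[C@]4(C[C@@H](O)C[C@H]4[C@H]2C(OS(=O)(=O)C(F)(F)F)=C1C)C[C@H]3O
F4 | step 5 | dimethyl 2-oxo-3-[(1S,2S)-2-(1,3-dioxolan-2-ylmethyl)-2-hydroxy-4-oxocyclopentyl]butanedioate | COC(=O)C(=O)C(C(=O)OC)[C@@H]1CC(=O)C[C@@]1(O)CC1OCCO1
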